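| setting | maple | elm | flask |
|---|---|---|---|
| solid substrate | 20 mM | 20 mM | 20 mM |
| free catalyst | 1 mM | 0.67 mM | 1.0 mM |
| temperature | 5 °C | 0 °C | 5 °C |
| remark | the very flask that is asked about, followed so far | run made earlier |  |
| time |  |  | 20 h |

- maple (time / h: target / %, solid substrate / %): 0.833: 15.3, 53.5; 2.50: 52.3, 0.9; 4.00: 68.3, 0.6; 6.00: 64.0, 0; 10.0: 45.0, 0; 12.0: 40.6, 0.3
- elm (time / h: target / %, solid substrate / %): 1.50: 12.8, 41.2; 2.50: 23.7, 25.5; 4.00: 38.0, 7.1; 8.00: 63.3, 0; 12.0: 63.0, 0; 20.0: 43.9, 0.6

(standard deviation of a reading: 0.5 percentage points)

- percent here means solid substrate units held: one resting dimer counts as two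
- solid substrate is a solid; its amount is given per volume of the solution
- target that was removed still counts
- what may be going on: starting material + free catalyst -> catalyst intermediate; catalyst intermediate <-> free catalyst + target; solid substrate <-> starting material; target <-> isomer of the product; 2 catalyst intermediate <-> resting dimer
- at the start none of the solid substrate is in solution
- additions bring no volume worth counting

- green: change nothing and wait 20 h more
- violet: at 20 h add free catalyst, 100% of the amount charged, then wait 20 h
- blue: at 20 h raise the temperature by 15 K, then wait 20 h
- amber: at 20 h take out 90% of the target then present, then wait 20 h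

- target, in percent of the solid substrate first charged, at 20 h
- what to do for the largest gain in target; "none" if nothing gains more than 2 percentage points (green / violet / blue / amber / none)
- target present, with what was taken out counted in, in percent of the solid substrate first charged, after green
- target present, with what was taken out counted in, in percent of the solid substrate first charged, after amber

- The time of reading, 20 h, lay beyond the last maple reading at 12.0 h, so I laid maple out as a ladder of time scales, in powers of ten where I could.
- On the fastest rung, solid substrate in maple fell from 53.5% to 0.9% of the charge between 0.833 h and 2.50 h, a tenfold drop every 0.940 h.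
- On the next rung, target in maple rose from 15.3% to 52.3% over that span, a pace that would pass the whole charge in 4.51 h, which is longer than the solid's decade.
- Target in maple then read 68.3% at 4.00 h; I took that high as kinetic control and the later fall as relaxation towards isomer of the product, that is, thermodynamic control.
- On the slowest rung, the maple drops of 19 percentage points and 4.4 points over 4.00 h and 2.00 h meant that a share 0.611 of the excess survived each 2.00 h.
- That reading gave 9.33 h: the decade time, the hours in which the excess of target over its plateau falls tenfold.
- The excess at 6.00 h read 30 points, which put the maple plateau at 33.7% of the charge.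
- From 6.00 h to 20 h is 1.50 decades, so I expected 34.7% of the charge as target in maple.
- Taking out 90% of that and letting the rest relax gave me 54.4% for amber; elm was still falling at its last reading, so I put no number on blue and chose amber.
- The forecast gave 35% now, 34% after green and 54.5% after amber, and chose amber: “Amber wins clearly”.
- Maple held 33.1% at 20 h, with 31.0% after green and 51.2% after amber; the gains were −2.1 points for green, −2.5 points for violet, 29 points for blue and 18 points for amber, so the best was blue, ahead of amber.

    starting material + free catalyst → catalyst intermediate (k = 0.590 M⁻¹ s⁻¹, Ea = 59.0 kJ mol⁻¹)
    catalyst intermediate ⇌ free catalyst + target (K = 0.0410 M, k = 0.00530 s⁻¹, Ea = 84.0 kJ mol⁻¹, ΔH = −26.0 kJ mol⁻¹)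
    solid substrate ⇌ starting material, rate k3*(cs3 - [starting material]) while solid is left; crystals form when [starting material] > cs3 (solubility = 11.0 mM, k = 4.20 × 10⁻⁴ s⁻¹)
    target ⇌ isomer of the product (K = 2.20, k = 3.80 × 10⁻⁵ s⁻¹, Ea = 91.0 kJ mol⁻¹, ΔH = −61.0 kJ mol⁻¹)
    2 catalyst intermediate ⇌ resting dimer, settled at all times (K = 1300 M⁻¹, ΔH = −38.0 kJ mol⁻¹)
    (constants at 5 °C)

- The step from target to isomer of the product, both ways, is the main reason that maple held 33.1% at 20 h, against 97.8% in the run without that step. Green lowered target in maple by 2.1 points. The step carries −61.0 kJ mol⁻¹, and with the back reaction of isomer of the product to target removed, blue brought −9.3 points instead of 29 points, so that back reaction is part of the reason for the gain.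
- For the neighbouring flask, the same charges and temperature read at 8.0 h, the decade time gave 52.0% target, and the computed flask held 53.3%.

(The readings are simulated with made-up constants; noise was put on by code.)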